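**Assumption:** the stereocentre in the SMILES is C8 of the undecyl chain and is (R); methyl 2‑(furan‑2‑yl)acetate and (R)‑4‑benzyl‑2‑oxazolidinone are taken as purchasable.

## Retrosynthetic overview

1. Target aldehyde ⇐ primary alcohol (Dess–Martin) ⇐ TBS ether.
2. Furan–C1 bond ⇐ terminal alkene (9‑BBN) + methyl 2‑(5‑bromofuran‑2‑yl)acetate by B‑alkyl Suzuki coupling. The furan ring is bought; no ring is formed in the route.
3. C6–C7 bond ⇐ β‑branched primary tosylate + hex‑5‑enyl Grignard (Cu‑catalysed), then tert‑butyl ester → CH2OTBS.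
4. Key C8–C9 bond and the only stereocentre ⇐ N‑hexanoyl (R)‑benzyloxazolidinone + tert‑butyl acrylate by an auxiliary‑controlled titanium‑enolate Michael addition.

## Route

**Step 1**
Reactants: 1 (R)-4-benzyl-1,3-oxazolidin-2-one; 2 hexanoyl chloride
Product: 4 (R)-4-benzyl-3-hexanoyl-1,3-oxazolidin-2-one, via lithium oxazolidinide 3 (not isolated)
Conditions: n-BuLi, THF, −78 °C; then 2, −78 → 0 °C
Reagents that add atoms: n-butyllithium, CCCC[Li] (its lithium ends in 3 only)
Why: N-acylation of the lithiated Evans auxiliary by the acid chloride is fast and irreversible at low temperature and leaves the ring stereocentre untouched.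

**Step 2**
Reactants: 4 (R)-4-benzyl-3-hexanoyl-1,3-oxazolidin-2-one; 5 tert-butyl acrylate
Product: 7 tert-butyl (4S)-4-{[(4R)-4-benzyl-2-oxo-1,3-oxazolidin-3-yl]carbonyl}octanoate, via (Z)-chlorotitanium enolate 6 (not isolated)
Conditions: TiCl4 (0.8 equiv), Ti(OiPr)4 (0.27 equiv), CH2Cl2, 0 °C; i-Pr2NEt (1.1 equiv), 1 h; then 5 (1.5 equiv), 0 °C, 3 h; aq NH4Cl
Reagents that add atoms: titanium tetrachloride, Cl[Ti](Cl)(Cl)Cl; titanium tetraisopropoxide, CC(C)O[Ti](OC(C)C)(OC(C)C)OC(C)C (their atoms end in 6 only)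
Why: In this Evans asymmetric Michael addition the chelated (Z)-titanium enolate attacks the acrylate from the face opposite the benzyl group, which sets the new α-centre as (S) (the later C8) with dr typically ≥95:5.

**Step 3**
Reactants: 7 tert-butyl (4S)-4-{[(4R)-4-benzyl-2-oxo-1,3-oxazolidin-3-yl]carbonyl}octanoate
Product: 8 tert-butyl (4S)-4-(hydroxymethyl)octanoate
Conditions: LiBH4 (1.5 equiv), H2O (1.5 equiv), Et2O, 0 °C
Reagents that add atoms: none
Why: Reductive auxiliary cleavage works because LiBH4 reduces the activated imide carbonyl much faster than the hindered tert-butyl ester, without epimerising the α-centre, and returns auxiliary 1.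

**Step 4**
Reactants: 8 tert-butyl (4S)-4-(hydroxymethyl)octanoate
Product: 9 tert-butyl (4S)-4-{[(4-methylbenzenesulfonyl)oxy]methyl}octanoate
Conditions: TsCl, Et3N, DMAP (cat.), CH2Cl2, 0 °C → rt
Reagents that add atoms: p-toluenesulfonyl chloride, Cc1ccc(cc1)S(=O)(=O)Cl
Why: O-sulfonylation (tosylation) of a primary alcohol is routine and does not involve the stereocentre.

**Step 5**
Reactants: 9 tert-butyl (4S)-4-{[(4-methylbenzenesulfonyl)oxy]methyl}octanoate; 10 6-bromohex-1-ene
Product: 12 tert-butyl (4R)-4-butylundec-10-enoate, via hex-5-enylmagnesium bromide 11 (not isolated)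
Conditions: 10, Mg, THF, rt → 40 °C; then 9, Li2CuCl4 (5 mol %), THF, −78 → 0 °C
Reagents that add atoms: magnesium, [Mg] (ends in 11 only)
Why: The Fouquet–Schlosser copper-catalysed Grignard–tosylate coupling displaces the primary tosylate at the CH2 next to the stereocentre while the tert-butyl ester survives below 0 °C, so the configuration is untouched (S → R is only a change of CIP priorities).

**Step 6**
Reactants: 12 tert-butyl (4R)-4-butylundec-10-enoate
Product: 13 (4R)-4-butylundec-10-en-1-ol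
Conditions: LiAlH4, THF, 0 °C → rt
Reagents that add atoms: none
Why: Hydride reduction of the ester to the primary alcohol is clean, and the isolated terminal alkene is inert to LiAlH4.

**Step 7**
Reactants: 13 (4R)-4-butylundec-10-en-1-ol
Product: 14 tert-butyl{[(4R)-4-butylundec-10-en-1-yl]oxy}dimethylsilane
Conditions: TBSCl, imidazole, CH2Cl2, rt
Reagents that add atoms: tert-butyldimethylsilyl chloride, CC(C)(C)[Si](C)(C)Cl
Why: Silyl ether protection of the primary alcohol keeps the future aldehyde carbon masked through hydroboration and cross-coupling.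

**Step 8**
Reactants: 15 methyl 2-(furan-2-yl)acetate
Product: 16 methyl 2-(5-bromofuran-2-yl)acetate
Conditions: NBS (1.0 equiv), DMF, −20 → 0 °C, dark; used at once
Reagents that add atoms: N-bromosuccinimide, BrN1C(=O)CCC1=O
Why: Electrophilic aromatic bromination of a 2-substituted furan with NBS in DMF goes to the free α-position C5 under ionic conditions that spare the side-chain CH2.

**Step 9**
Reactants: 14 tert-butyl{[(4R)-4-butylundec-10-en-1-yl]oxy}dimethylsilane; 16 methyl 2-(5-bromofuran-2-yl)acetate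
Product: 18 methyl 2-{5-[(8R)-8-butyl-11-{[tert-butyl(dimethyl)silyl]oxy}undecyl]furan-2-yl}acetate, via B-alkyl-9-BBN 17 (not isolated)
Conditions: 9-BBN (1.3 equiv), THF, 0 °C → rt; then 16 (1.2 equiv), PdCl2(dppf) (5 mol %), AsPh3 (5 mol %), Cs2CO3 (2 equiv), DMF/THF/H2O, rt
Reagents that add atoms: 9-borabicyclo[3.3.1]nonane, B1C2CCCC1CCC2 (its boron and C8 frame end in 17 only)
Why: Anti-Markovnikov hydroboration of the terminal alkene followed by B-alkyl Suzuki–Miyaura coupling joins C1 to the furan at room temperature with a mild base that the methyl ester and the remote stereocentre tolerate.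

**Step 10**
Reactants: 18 methyl 2-{5-[(8R)-8-butyl-11-{[tert-butyl(dimethyl)silyl]oxy}undecyl]furan-2-yl}acetate
Product: 19 methyl 2-{5-[(8R)-8-butyl-11-hydroxyundecyl]furan-2-yl}acetate
Conditions: TBAF (1.5 equiv), AcOH (1.5 equiv), THF, 0 °C → rt
Reagents that add atoms: none
Why: Fluoride-mediated desilylation buffered with acetic acid frees the primary alcohol without enolising the furylacetate or opening the furan.

**Step 11**
Reactants: 19 methyl 2-{5-[(8R)-8-butyl-11-hydroxyundecyl]furan-2-yl}acetate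
Product: 20 methyl 2-{5-[(8R)-8-butyl-11-oxoundecyl]furan-2-yl}acetate
Conditions: Dess–Martin periodinane (1.3 equiv), pyridine, CH2Cl2, 0 °C → rt
Reagents that add atoms: none
Why: Dess–Martin oxidation under pyridine buffering stops at the aldehyde and tolerates the electron-rich furan and the ester, and the γ-stereocentre cannot epimerise.

## Compound list

1 | (R)-4-benzyl-1,3-oxazolidin-2-one | O=C1N[C@H](Cc2ccccc2)CO1 | starting material
2 | hexanoyl chloride | CCCCCC(=O)Cl | starting material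
3 | lithium (R)-4-benzyl-2-oxo-1,3-oxazolidin-3-ide | [Li]N1[C@H](Cc2ccccc2)COC1=O | intermediate (not isolated)
4 | (R)-4-benzyl-3-hexanoyl-1,3-oxazolidin-2-one | CCCCCC(=O)N1[C@H](Cc2ccccc2)COC1=O | intermediate
5 | tert-butyl acrylate | C=CC(=O)OC(C)(C)C | starting material
6 | (Z)-dichloro(isopropoxy)titanium enolate of 4 | CCCC/C=C(\O[Ti](Cl)(Cl)OC(C)C)N1[C@H](Cc2ccccc2)COC1=O | intermediate (not isolated)
7 | tert-butyl (4S)-4-{[(4R)-4-benzyl-2-oxo-1,3-oxazolidin-3-yl]carbonyl}octanoate | CCCC[C@@H](CCC(=O)OC(C)(C)C)C(=O)N1[C@H](Cc2ccccc2)COC1=O | intermediate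
8 | tert-butyl (4S)-4-(hydroxymethyl)octanoate | CCCC[C@@H](CCC(=O)OC(C)(C)C)CO | intermediate
9 | tert-butyl (4S)-4-{[(4-methylbenzenesulfonyl)oxy]methyl}octanoate | CCCC[C@@H](CCC(=O)OC(C)(C)C)COS(=O)(=O)c1ccc(C)cc1 | intermediate
10 | 6-bromohex-1-ene | BrCCCCC=C | starting material
11 | hex-5-en-1-ylmagnesium bromide | C=CCCCC[Mg]Br | intermediate (not isolated)
12 | tert-butyl (4R)-4-butylundec-10-enoate | CCCC[C@@H](CCC(=O)OC(C)(C)C)CCCCCC=C | intermediate
13 | (4R)-4-butylundec-10-en-1-ol | CCCC[C@@H](CCCO)CCCCCC=C | intermediate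
14 | tert-butyl{[(4R)-4-butylundec-10-en-1-yl]oxy}dimethylsilane | CCCC[C@@H](CCCO[Si](C)(C)C(C)(C)C)CCCCCC=C | intermediate
15 | methyl 2-(furan-2-yl)acetate | COC(=O)Cc1ccco1 | starting material
16 | methyl 2-(5-bromofuran-2-yl)acetate | COC(=O)Cc1ccc(Br)o1 | intermediate
17 | 9-[(8R)-8-butyl-11-{[tert-butyl(dimethyl)silyl]oxy}undecyl]-9-borabicyclo[3.3.1]nonane | CCCC[C@@H](CCCO[Si](C)(C)C(C)(C)C)CCCCCCCB1C2CCCC1CCC2 | intermediate (not isolated)
18 | methyl 2-{5-[(8R)-8-butyl-11-{[tert-butyl(dimethyl)silyl]oxy}undecyl]furan-2-yl}acetate | CCCC[C@@H](CCCO[Si](C)(C)C(C)(C)C)CCCCCCCc1ccc(CC(=O)OC)o1 | intermediate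
19 | methyl 2-{5-[(8R)-8-butyl-11-hydroxyundecyl]furan-2-yl}acetate | CCCC[C@@H](CCCO)CCCCCCCc1ccc(CC(=O)OC)o1 | intermediate
20 | methyl 2-{5-[(8R)-8-butyl-11-oxoundecyl]furan-2-yl}acetate | CCCC[C@@H](CCC=O)CCCCCCCc1ccc(CC(=O)OC)o1 | target

## Summary

Total step count: 11. Longest linear sequence: 10 steps (1 → 4 → 7 → 8 → 9 → 12 → 13 → 14 → 18 → 19 → 20); step 8 is a one-step side branch.

Steps most likely to fail:

**Step 5.** The tosylate is β-branched, so the copper-catalysed displacement is slow and Grignard attack on the ester can compete. The fallback reverses the polarity and sets out from 8. Appel iodination (I2, PPh3, imidazole, CH2Cl2) gives tert-butyl (4S)-4-(iodomethyl)octanoate F1. Zinc insertion (Zn dust, LiCl, THF) gives the ester-tolerant [(2S)-2-butyl-5-(tert-butoxy)-5-oxopentyl]zinc iodide F2. A palladium-catalysed alkyl–alkyl Negishi coupling of F2 with 10 (Pd2(dba)3, PCyp3, N-methylimidazole, THF/NMP, 80 °C) comes back to the route at 12.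

**Step 9.** Bromofuran 16 is labile, and the coupling must outrun protodeboronation and ester hydrolysis. The fallback uses no halofuran and no palladium and sets out from 14. Hydroboration–oxidation (9-BBN; NaOH, H2O2) gives (8R)-8-butyl-11-{[tert-butyl(dimethyl)silyl]oxy}undecan-1-ol F3. Appel iodination gives tert-butyl{[(4R)-4-butyl-11-iodoundecyl]oxy}dimethylsilane F4. Alkylation of 2-furyllithium (furan, n-BuLi, THF, 0 °C → rt) with F4 gives tert-butyl{[(4R)-4-butyl-11-(furan-2-yl)undecyl]oxy}dimethylsilane F5. Radical C5–H alkylation of F5 with methyl 2-[(ethoxycarbonothioyl)sulfanyl]acetate F6 (from potassium O-ethyl xanthate and methyl bromoacetate in acetone) and dilauroyl peroxide in refluxing 1,2-dichloroethane comes back to the route at 18.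

**Step 3.** Possible problems are endocyclic opening of the hindered imide, partial ester reduction, or δ-lactonisation of 8. The fallback sets out from 7. Hydrolytic auxiliary removal (LiOH, H2O2, THF/H2O, 0 °C; Na2SO3) gives (2S)-2-butyl-5-(tert-butoxy)-5-oxopentanoic acid F7. Chemoselective borane reduction of the acid (BH3·THF, 0 °C) comes back to the route at 8.

## Further compounds

F1 | step 5 | tert-butyl (4S)-4-(iodomethyl)octanoate | CCCC[C@@H](CCC(=O)OC(C)(C)C)CI
F2 | step 5 | [(2S)-2-butyl-5-(tert-butoxy)-5-oxopentyl]zinc iodide | CCCC[C@@H](CCC(=O)OC(C)(C)C)C[Zn]I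
F3 | step 9 | (8R)-8-butyl-11-{[tert-butyl(dimethyl)silyl]oxy}undecan-1-ol | CCCC[C@@H](CCCO[Si](C)(C)C(C)(C)C)CCCCCCCO
F4 | step 9 | tert-butyl{[(4R)-4-butyl-11-iodoundecyl]oxy}dimethylsilane | CCCC[C@@H](CCCO[Si](C)(C)C(C)(C)C)CCCCCCCI
F5 | step 9 | tert-butyl{[(4R)-4-butyl-11-(furan-2-yl)undecyl]oxy}dimethylsilane | CCCC[C@@H](CCCO[Si](C)(C)C(C)(C)C)CCCCCCCc1ccco1
F6 | step 9 | methyl 2-[(ethoxycarbonothioyl)sulfanyl]acetate | CCOC(=S)SCC(=O)OC
F7 | step 3 | (2S)-2-butyl-5-(tert-butoxy)-5-oxopentanoic acid | CCCC[C@@H](CCC(=O)OC(C)(C)C)C(=O)O
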